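## Structural features

- The target is an 18-membered macrocyclic bis(bibenzyl) built from four six-membered rings: a 2-methoxy-1,4-benzoquinone (ring A), a para-phenylene (ring B), a 1,2,4-trisubstituted phenol (ring C) and a meta-phenylene (ring D).
- Ring A C6 is tied to ring B by a CH2–CH2 bridge. The para oxygen of ring B is bonded to C1 of ring C, which carries the free OH at C2 and a second CH2–CH2 bridge at C5 leading to ring D. The meta oxygen of ring D closes the macrocycle at C5 of ring A.
- In ring A the C1 carbonyl lies between C2 (OMe) and C6 (bridge), and the C4 carbonyl lies between C3 (H) and C5 (aryloxy).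
- There are no stereocentres, so no relative or absolute configuration has to be set.
- The fragile parts are the quinone, which is reducible and is a vinylogous aryl ester at C5 that nucleophiles can displace, and the oxidisable ring C phenol. Both have to be unveiled at the very end.
- The real difficulty is twofold: closing the 18-membered ring, and building the fully differentiated, pentasubstituted ring A.
- The feature used by the key step is the bridge ring A C6–CH2–CH2–ring B. Both of its carbons are benzylic, which is the pattern left when nitrogen is excised from a dibenzylamine.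

## Logic of the disconnections

**22 to 21.** The C1=O and C4=O groups of ring A are traced back to C1–OH and C4–OMe. The quinone cannot survive bases, hydrides, copper or radicals, whereas the arene can, so ring A is carried as a plain para-methoxyphenol. The forward oxidation must then select ring A over the ring C phenol of 21 and must release the C4 methyl group as methanol.

**21 to 20.** Both phenolic O–H bonds are replaced by O–CH2Ph. Masked phenols cannot react with an electrophilic nitrogen reagent or quench benzylic radicals, and one of the two ethers is already present in 1. The demand is one hydrogenolysis that removes both groups without touching diaryl ethers or bibenzyl bonds.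

**20 to 17.** The CH2–CH2 bond between ring A C6 and ring B is cut and an NH is inserted. Joining two sp3 carbons in a macrocyclisation is hard; a C–N–C unit is easy to close. The 18-membered carbocyclic bridge thus becomes a 19-membered dibenzylamine. The forward step must excise nitrogen as N2 and let the two benzylic radicals recombine faster than they abstract hydrogen or separate.

**17 to 14 (through 16 and 15).** The bond between the ring A benzylic carbon and nitrogen is cut to an aldehyde and a primary amine. Imine formation is reversible, so oligomers can revert and funnel to the ring under dilution. This opens the macrocycle to a chain that holds all four rings. The demand is that the amine stays masked until ring closure. Nitrogen is therefore carried as a carbamate from 8 onward, so no nitrile has to be reduced beside the ring A aldehyde and no acetal is needed.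

**14 to 13 to 12.** The ring A O–benzyl bond and then the ring A C6–CHO bond are cut. In 12 the only free position ortho to the phenol is C6 and the para position is blocked, so an ortho-specific formylation has one site to choose. Ring A is simplified to a phenol with one free ortho hydrogen. The forward step must work at a carbon flanked by OH and aryloxy and must avoid C3 between the two methoxy groups.

**12 to 10 (through 11).** The ring A C1–O bond is traced back to a C1–CHO bond. The aldehyde is the handle that the commercial bromide 9 already carries. The demand is a Baeyer–Villiger migration of the electron-rich aryl group without oxidation of the carbamate.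

**10 to 8 and 9.** The bond from the ring D oxygen to ring A C5 is cut. This is the convergent union of the three-ring phenol with a ring A building block that has every oxygen in place. The forward Ullmann coupling must tolerate an electron-rich, ortho-substituted bromide and must arylate oxygen, not the carbamate nitrogen.

**8 to 6 (through 7).** The CH2–NHBoc group is traced back to C≡N, and the CH2–CH2 bridge between rings C and D to CH=CH. The nitrile is the activating group of the first step and the alkene is what an olefination leaves. One reductive operation should set both, but the reductant must spare the benzyl ether and deliver the amine already protected.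

**6 to 3 and 5.** The C=C bond between rings C and D is cut to an aldehyde and a benzylic phosphonium salt. The ylide must react in the presence of its own free phenol. Alkene geometry does not matter.

**3 to 1 and 2; 5 to 4.** The bond from the ring C oxygen to ring B is cut; the para nitrile makes the fluoride of 2 displaceable. The C–P bond of 5 is cut back to the benzylic alcohol 4. Both forward steps are simple substitutions.

## Other disconnections considered

**Alternative 1:** The cut is the diaryl ether bond from the ring B oxygen to C1 of ring C.

- Forward step: the open precursor A1 carries ring C as a 2,6-dibromophenol and ring B as a 2,6-dichlorophenol. Tl(NO3)3 (trivalent thallium) oxidises the dibromophenol, the ring B oxygen adds at the ortho carbon, and zinc removes the geminal bromine and rearomatises to A2.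
- In its favour: it follows the likely biogenesis. The macrocycle is closed by the bond that nature closes, both bibenzyl bridges are made beforehand by ordinary chemistry, and the halogens fix which phenol is oxidised and where the oxygen attacks. Making a native bond, with no atom inserted and then removed from the skeleton, is a point on which this plan is the better one.
- Against it here: three halogens must be introduced and later removed. Zinc and the final dehalogenation both reduce the quinone, so it must be reoxidised. The electron-rich ring A has to pass through a two-electron phenol oxidation. Stoichiometric thallium is a serious toxicity burden.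
- Comparison: the chosen plan deletes one nitrogen tracelessly, whereas this one deletes three halogens. The mechanisms differ (polar phenoxonium capture versus radical-pair recombination), and both are intramolecular. Step count is expected to be equal at best and probably two or three steps longer.

**Alternative 2:** The cut is ring A itself, opened at the C1–C2 bond to a four-carbon squarate unit and a two-carbon alkyne.

- Forward step: heating the macrocyclic 4-hydroxy-4-(methoxyethynyl)cyclobutenone A3 opens the four-membered ring to an enynylketene. This closes to the six-membered ring and shifts hydrogen to C3, giving A4.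
- In its favour: the quinone appears at the correct oxidation level, and the positions of OMe, H, aryloxy and alkyl follow from the mechanism. No electron-rich arene has to be oxidised next to a free phenol. On end-game selectivity this plan is the better one.
- Against it here: the 18-membered ring must already be closed around a strained, electrophilic cyclobutenedione derivative. The aryloxy group on the cyclobutene is a vinylogous aryl ester, which a metalated methoxyethyne could displace instead of adding to the carbonyl. The last benzyl ether must be removed in the presence of the quinone.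
- Comparison: the mechanism is a thermal pericyclic cascade with no reagent, cleaner in principle than a radical pair. The macrocyclisation problem is not solved, only moved to a less stable substrate. Ring A needs fewer adjustments, but the squarate macrocycle costs more, so step economy is expected to be about equal.

**Alternative 3:** The cut is ring D, taken apart into a 2-aryloxy-1,3-diene and a two-carbon dienophile; the macrocycle is closed at the future C2–C3 bond of ring D.

- Forward step: the second-generation Grubbs catalyst under ethene joins the ethynyl ether on the ring A oxygen of A5 with the terminal alkene of the butenyl chain. This gives the macrocyclic diene A6 with the methylene carbon on C1. A Diels–Alder reaction with an ethyne equivalent and aromatisation would then build ring D.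
- In its favour: ring-closing metathesis is catalytic and among the most dependable macrocyclisations. On reliability of the ring-closing event it is the equal of the reductive amination and is better than the nitrogen deletion. It also avoids the Ullmann coupling at the crowded ring A carbon.
- Against it here: the aryl ethynyl ether on a di-ortho-substituted phenol is sensitive to hydration and needs two steps to install. Only the s-cis diene with an E ring alkene can cycloadd. Forming a meta-bridged arene inside the ring adds strain. Cycloaddition, aromatisation, hydrogenolysis and oxidation all follow the key step.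
- Comparison: the route is expected to be about three steps longer, with ruthenium carbene chemistry in place of a radical pair. The chosen plan has the shorter end game and starts from simpler materials.

Key step: step 10

Assumption: ring letters are A (quinone; C1 carbonyl between C2–OMe and C6–bridge, C4 carbonyl, C5 aryloxy), B (para-phenylene), C (phenol; C1 O-aryl, C2 OH, C5 bridge) and D (meta-phenylene). The alkene 6 is carried as an E/Z mixture because step 4 saturates it. The atom counts of the macrocycles (19 in 17, 18 in 20 to 22) and the ring A pattern were checked against the target and needed no correction.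

## Route

Step 1
Reactants: 1 4-(benzyloxy)-3-hydroxybenzaldehyde; 2 4-fluorobenzonitrile
Product: 3 4-[2-(benzyloxy)-5-formylphenoxy]benzonitrile
Conditions: K2CO3, DMF, 90 °C
Reagents that add atoms: none
Why: Nucleophilic aromatic substitution (SNAr): the phenoxide of 1 displaces fluoride para to the nitrile, which stabilises the Meisenheimer intermediate; the non-enolisable aldehyde is untouched by carbonate.

Step 2
Reactants: 4 3-hydroxybenzyl alcohol
Product: 5 (3-hydroxybenzyl)triphenylphosphonium bromide
Conditions: PPh3·HBr, MeCN, reflux
Reagents that add atoms: triphenylphosphine hydrobromide, [Br-].c1ccc(cc1)[PH+](c1ccccc1)c1ccccc1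
Why: Phosphonium salt formation from a benzylic alcohol: HBr activates the benzylic C–O bond and PPh3 captures the carbon by substitution; the phenol does not react.

Step 3
Reactants: 3 4-[2-(benzyloxy)-5-formylphenoxy]benzonitrile; 5 (3-hydroxybenzyl)triphenylphosphonium bromide
Product: 6 4-{2-(benzyloxy)-5-[2-(3-hydroxyphenyl)ethenyl]phenoxy}benzonitrile (E/Z mixture)
Conditions: KOtBu (2.2 equiv), THF, 0 °C to rt
Reagents that add atoms: none
Why: Wittig olefination: two equivalents of base give the phenoxide ylide, which adds to the aromatic aldehyde while the nitrile is inert to a semi-stabilised ylide; the geometry is irrelevant because step 4 saturates the alkene.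

Step 4
Reactants: 6 4-{2-(benzyloxy)-5-[2-(3-hydroxyphenyl)ethenyl]phenoxy}benzonitrile
Product: 8 tert-butyl N-{4-[2-(benzyloxy)-5-(3-hydroxyphenethyl)phenoxy]benzyl}carbamate, via primary amine 7 (not isolated)
Conditions: NiCl2·6H2O (0.2 equiv), NaBH4 (excess), Boc2O, MeOH–THF, 0 °C to rt; then K2CO3, MeOH
Reagents that add atoms: di-tert-butyl dicarbonate, CC(C)(C)OC(=O)OC(=O)OC(C)(C)C
Why: Nickel boride reduction (Ni2B formed from NiCl2 and NaBH4): the catalyst should hydrogenate the stilbene double bond and reduce the nitrile to amine 7, which Boc2O traps at once so that no secondary amine forms; aryl benzyl ethers are inert to Ni2B, and any carbonate formed on the phenol is methanolysed in the basic work-up.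

Step 5
Reactants: 8 tert-butyl N-{4-[2-(benzyloxy)-5-(3-hydroxyphenethyl)phenoxy]benzyl}carbamate; 9 5-bromo-2,4-dimethoxybenzaldehyde
Product: 10 tert-butyl N-(4-{2-(benzyloxy)-5-[3-(5-formyl-2,4-dimethoxyphenoxy)phenethyl]phenoxy}benzyl)carbamate
Conditions: CuI (10 mol %), N,N-dimethylglycine hydrochloride (30 mol %), Cs2CO3, 1,4-dioxane, 100 °C
Reagents that add atoms: none
Why: Ullmann diaryl ether synthesis with monovalent copper and an amino acid ligand: the caesium phenoxide of 8 couples with the aryl bromide, while the much less acidic carbamate N–H should not be arylated, as in O-arylations of N-Boc tyrosine esters.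

Step 6
Reactants: 10 tert-butyl N-(4-{2-(benzyloxy)-5-[3-(5-formyl-2,4-dimethoxyphenoxy)phenethyl]phenoxy}benzyl)carbamate
Product: 12 tert-butyl N-(4-{2-(benzyloxy)-5-[3-(5-hydroxy-2,4-dimethoxyphenoxy)phenethyl]phenoxy}benzyl)carbamate, via aryl formate 11 (not isolated)
Conditions: mCPBA, CH2Cl2, 0 °C to rt; then K2CO3 (cat.), MeOH, rt
Reagents that add atoms: mCPBA (3-chloroperoxybenzoic acid), OOC(=O)c1cccc(Cl)c1
Why: Dakin-type oxidation by Baeyer–Villiger reaction: the electron-rich 2,4-dimethoxyaryl group migrates in the Criegee intermediate to give formate 11, which mild methanolysis cleaves; carbamate, benzyl ether and diaryl ethers are not attacked by the peracid at this temperature.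

Step 7
Reactants: 12 tert-butyl N-(4-{2-(benzyloxy)-5-[3-(5-hydroxy-2,4-dimethoxyphenoxy)phenethyl]phenoxy}benzyl)carbamate
Product: 13 tert-butyl N-(4-{2-(benzyloxy)-5-[3-(2-formyl-3-hydroxy-4,6-dimethoxyphenoxy)phenethyl]phenoxy}benzyl)carbamate
Conditions: MgCl2, Et3N, (CH2O)n, MeCN, reflux
Reagents that add atoms: paraformaldehyde (reacting as formaldehyde), C=O
Why: Magnesium-mediated ortho-formylation of a phenol (Casnati–Skattebøl): the magnesium phenoxide delivers formaldehyde to the ortho carbon through a chelate and a second formaldehyde oxidises the hydroxymethyl group; the only free ortho position is the future C6 and the para position is blocked, so the aldehyde should enter between OH and aryloxy and not between the methoxy groups.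

Step 8
Reactants: 13 tert-butyl N-(4-{2-(benzyloxy)-5-[3-(2-formyl-3-hydroxy-4,6-dimethoxyphenoxy)phenethyl]phenoxy}benzyl)carbamate
Product: 14 tert-butyl N-[4-(2-(benzyloxy)-5-{3-[3-(benzyloxy)-2-formyl-4,6-dimethoxyphenoxy]phenethyl}phenoxy)benzyl]carbamate
Conditions: BnBr, K2CO3, DMF, rt to 50 °C
Reagents that add atoms: benzyl bromide, BrCc1ccccc1
Why: Williamson ether synthesis on the salicylaldehyde phenol; carbonate does not deprotonate the carbamate, so alkylation should occur on oxygen only.

Step 9
Reactants: 14 tert-butyl N-[4-(2-(benzyloxy)-5-{3-[3-(benzyloxy)-2-formyl-4,6-dimethoxyphenoxy]phenethyl}phenoxy)benzyl]carbamate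
Product: 17 nineteen-membered macrocyclic dibenzylamine (ring A C6–CH2–NH–CH2–ring B; rings A and C as benzyl ethers), via amino aldehyde 15 (not isolated), via macrocyclic imine 16 (not isolated)
Conditions: TFA, CH2Cl2, 0 °C; evaporate; syringe-pump addition to iPr2NEt, 4 Å MS, ClCH2CH2Cl (1 mM), rt; then NaBH(OAc)3, AcOH, rt
Reagents that add atoms: none
Why: Boc acidolysis followed by macrocyclic reductive amination: the ammonium salt of 15 is freed by base under high dilution and condenses reversibly with the ring A aldehyde to the 19-membered imine 16, so oligomers can revert to the ring; NaBH(OAc)3 reduces the iminium ion faster than the hindered aldehyde.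

Step 10
Reactants: 17 nineteen-membered macrocyclic dibenzylamine
Product: 20 eighteen-membered macrocycle with rings A and C as benzyl ethers (ring A C6–CH2–CH2–ring B), via N-amino amide adduct 18 (not isolated), via isodiazene 19 (not isolated)
Conditions: N-(benzyloxy)-N-(pivaloyloxy)-4-(trifluoromethyl)benzamide (1.5 equiv), THF (5 mM), 45 °C
Reagents that add atoms: none
Why: The secondary amine attacks the nitrogen of the anomeric amide and displaces pivalate to give adduct 18; a 1,2-shift of the benzyloxy group from nitrogen to the acyl carbon then expels benzyl 4-(trifluoromethyl)benzoate and leaves the isodiazene 19. Loss of N2 from 19 gives a pair of benzylic radicals that recombine to the CH2–CH2 bond between ring A C6 and ring B. The closest known reaction type is nitrogen deletion of secondary amines with anomeric amides, related to the Overberger–Lombardino fragmentation of 1,1-disubstituted hydrazines. The 18-membered ring closes by ring contraction of the 19-membered amine, that is, by recombination of two radical centres that remain joined through the rest of the macrocycle, not by a radical addition. No stereocentre is formed. The step needs recombination to beat hydrogen abstraction from the solvent and escape to intermolecular coupling. Three things secure this: both radicals are benzylic and poor hydrogen abstractors, they are born as a singlet pair in the same N2 extrusion, and the tether holds them together, helped by the dilute solution. Chemoselectivity rests on the amine being the only nucleophilic N–H or O–H site, since both phenols are benzyl ethers.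

Step 11
Reactants: 20 eighteen-membered macrocycle with rings A and C as benzyl ethers
Product: 21 eighteen-membered macrocyclic bis-phenol (ring A 1-hydroxy-2,4-dimethoxy; ring C 2-hydroxy)
Conditions: H2 (1 atm), Pd/C (10% palladium on carbon), EtOAc–MeOH, rt
Reagents that add atoms: none
Why: Catalytic hydrogenolysis of two aryl benzyl ethers; diaryl ethers, methyl ethers and the bibenzyl C–C bonds are stable to hydrogen over palladium at ambient pressure.

Step 12
Reactants: 21 eighteen-membered macrocyclic bis-phenol
Product: 22 CNP0332646.0
Conditions: PhI(OAc)2 (1.05 equiv), MeCN–H2O, 0 °C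
Reagents that add atoms: water, O
Why: Oxidative demethylation of a para-methoxyphenol with trivalent iodine: the ring A phenol is oxidised to a phenoxonium ion, water adds at C4 and the hemiketal expels methanol to leave the 1,4-quinone; ring A carries three further oxygen donors and is far easier to oxidise than the ring C phenol, so one equivalent at 0 °C should stop at 22.

## Compound list

1 | 4-(benzyloxy)-3-hydroxybenzaldehyde | O=Cc1ccc(OCc2ccccc2)c(O)c1 | starting material
2 | 4-fluorobenzonitrile | N#Cc1ccc(F)cc1 | starting material
3 | 4-[2-(benzyloxy)-5-formylphenoxy]benzonitrile | N#Cc1ccc(Oc2cc(C=O)ccc2OCc2ccccc2)cc1 | intermediate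
4 | 3-hydroxybenzyl alcohol | OCc1cccc(O)c1 | starting material
5 | (3-hydroxybenzyl)triphenylphosphonium bromide | [Br-].Oc1cccc(C[P+](c2ccccc2)(c2ccccc2)c2ccccc2)c1 | intermediate
6 | 4-{2-(benzyloxy)-5-[2-(3-hydroxyphenyl)ethenyl]phenoxy}benzonitrile, E/Z mixture (geometry not defined) | N#Cc1ccc(Oc2cc(C=Cc3cccc(O)c3)ccc2OCc2ccccc2)cc1 | intermediate
7 | 3-(2-{3-[4-(aminomethyl)phenoxy]-4-(benzyloxy)phenyl}ethyl)phenol (primary amine, not isolated) | NCc1ccc(Oc2cc(CCc3cccc(O)c3)ccc2OCc2ccccc2)cc1 | intermediate
8 | tert-butyl N-{4-[2-(benzyloxy)-5-(3-hydroxyphenethyl)phenoxy]benzyl}carbamate | CC(C)(C)OC(=O)NCc1ccc(Oc2cc(CCc3cccc(O)c3)ccc2OCc2ccccc2)cc1 | intermediate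
9 | 5-bromo-2,4-dimethoxybenzaldehyde | COc1cc(OC)c(Br)cc1C=O | starting material
10 | tert-butyl N-(4-{2-(benzyloxy)-5-[3-(5-formyl-2,4-dimethoxyphenoxy)phenethyl]phenoxy}benzyl)carbamate | CC(C)(C)OC(=O)NCc1ccc(Oc2cc(CCc3cccc(Oc4cc(C=O)c(OC)cc4OC)c3)ccc2OCc2ccccc2)cc1 | intermediate
11 | formate ester of phenol 12 (aryl formate, not isolated) | CC(C)(C)OC(=O)NCc1ccc(Oc2cc(CCc3cccc(Oc4cc(OC=O)c(OC)cc4OC)c3)ccc2OCc2ccccc2)cc1 | intermediate
12 | tert-butyl N-(4-{2-(benzyloxy)-5-[3-(5-hydroxy-2,4-dimethoxyphenoxy)phenethyl]phenoxy}benzyl)carbamate | CC(C)(C)OC(=O)NCc1ccc(Oc2cc(CCc3cccc(Oc4cc(O)c(OC)cc4OC)c3)ccc2OCc2ccccc2)cc1 | intermediate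
13 | tert-butyl N-(4-{2-(benzyloxy)-5-[3-(2-formyl-3-hydroxy-4,6-dimethoxyphenoxy)phenethyl]phenoxy}benzyl)carbamate | CC(C)(C)OC(=O)NCc1ccc(Oc2cc(CCc3cccc(Oc4c(C=O)c(O)c(OC)cc4OC)c3)ccc2OCc2ccccc2)cc1 | intermediate
14 | tert-butyl N-[4-(2-(benzyloxy)-5-{3-[3-(benzyloxy)-2-formyl-4,6-dimethoxyphenoxy]phenethyl}phenoxy)benzyl]carbamate | CC(C)(C)OC(=O)NCc1ccc(Oc2cc(CCc3cccc(Oc4c(C=O)c(OCc5ccccc5)c(OC)cc4OC)c3)ccc2OCc2ccccc2)cc1 | intermediate
15 | 2-(3-{3-[4-(aminomethyl)phenoxy]-4-(benzyloxy)phenethyl}phenoxy)-6-(benzyloxy)-3,5-dimethoxybenzaldehyde (present as its trifluoroacetate, not isolated) | NCc1ccc(Oc2cc(CCc3cccc(Oc4c(C=O)c(OCc5ccccc5)c(OC)cc4OC)c3)ccc2OCc2ccccc2)cc1 | intermediate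
16 | nineteen-membered macrocyclic imine, ring A C6–CH=N–CH2–ring B, E geometry expected (not isolated) | COc1cc(OC)c2c(c1OCc1ccccc1)/C=N/Cc1ccc(cc1)Oc1cc(ccc1OCc1ccccc1)CCc1cccc(c1)O2 | intermediate
17 | nineteen-membered macrocyclic dibenzylamine, rings A and C as benzyl ethers | COc1cc(OC)c2c(c1OCc1ccccc1)CNCc1ccc(cc1)Oc1cc(ccc1OCc1ccccc1)CCc1cccc(c1)O2 | intermediate
18 | adduct of 17 with the anomeric amide: ring nitrogen bonded to N(OCH2Ph)C(=O)C6H4CF3 (not isolated) | COc1cc(OC)c2c(c1OCc1ccccc1)CN(N(OCc1ccccc1)C(=O)c1ccc(cc1)C(F)(F)F)Cc1ccc(cc1)Oc1cc(ccc1OCc1ccccc1)CCc1cccc(c1)O2 | intermediate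
19 | macrocyclic isodiazene (1,1-diazene) on the ring nitrogen (not isolated) | COc1cc(OC)c2c(c1OCc1ccccc1)C[N+](=[N-])Cc1ccc(cc1)Oc1cc(ccc1OCc1ccccc1)CCc1cccc(c1)O2 | intermediate
20 | eighteen-membered macrocycle, ring A as benzyl-protected methoxyhydroquinone methyl ether, ring C as benzyl ether | COc1cc(OC)c2c(c1OCc1ccccc1)CCc1ccc(cc1)Oc1cc(ccc1OCc1ccccc1)CCc1cccc(c1)O2 | intermediate
21 | eighteen-membered macrocyclic bis-phenol (ring A 1-OH, 2-OMe, 4-OMe; ring C 2-OH) | COc1cc(OC)c2c(c1O)CCc1ccc(cc1)Oc1cc(ccc1O)CCc1cccc(c1)O2 | intermediate
22 | CNP0332646.0, the macrocyclic 2-methoxy-1,4-benzoquinone | COC1=CC(=O)C2=C(CCc3ccc(cc3)Oc3cc(ccc3O)CCc3cccc(c3)O2)C1=O | target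

## Step count and risk

Total step count: 12. Longest linear sequence: 11 steps (steps 1 and 3 to 12, from 1 to 22); step 2 is the one-step branch.

**Step 10 (key step).** Nitrogen transfer may be slow because the amine sits next to the doubly ortho-substituted ring A. Once the radical pair forms, it may abstract hydrogen from THF or from the neighbouring O-benzyl methylene, or the radicals may couple between molecules, leading to ring-opened or oligomeric material. Fallback, from 17 back to 20: build the isodiazene stepwise with a small electrophile and extrude N2 in a solvent that donates no hydrogen (Overberger–Lombardino sequence). Nitrosation with tBuONO in CH2Cl2 should give the N-nitrosamine F1. Reduction with LiAlH4 in THF should give the N-amino amine F2. Oxidation with HgO (divalent mercury) in benzene should regenerate 19, which loses N2 and closes to 20.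

**Step 9.** Intermolecular imine formation may outrun ring closure and give linear and cyclic oligomers. Slow condensation at the di-ortho-substituted aldehyde may also let the hydride reduce the aldehyde. Fallback, from 14 back to 17: close the ring by irreversible N-alkylation of a sulfonamide (Fukuyama–Mitsunobu). TFA and then 2-nitrobenzenesulfonyl chloride with Et3N should give the sulfonamide aldehyde F3. NaBH4 in MeOH should give the benzylic alcohol F4. DIAD and PPh3 in dilute toluene should close the N-sulfonyl macrocycle F5. PhSH with K2CO3 in DMF should release 17.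

**Step 4.** Saturation of the E alkene may lag behind nitrile reduction, or the free amine may condense with partly reduced imine before Boc2O captures it. Fallback, from 6 back to 8: split the two reductions. Diimide (TsNHNH2, NaOAc, DME–H2O, reflux) should reduce only the alkene to 4-{2-(benzyloxy)-5-(3-hydroxyphenethyl)phenoxy}benzonitrile F6. The conditions of step 4 should then convert the nitrile of F6 into 8.

**Step 5.** Coupling at the electron-rich, ortho-methoxy bromide may be sluggish, so protodebromination, carbamate N-arylation or base-induced degradation of the aldehyde may compete. Fallback, from 9 and 8 back to 10: reverse the role of the ring A partner to a boron nucleophile. Miyaura borylation of 9 (B2pin2, PdCl2(dppf), KOAc, dioxane, 90 °C) should give the pinacol boronate F7. NaIO4 and NH4OAc in aqueous acetone should give 5-formyl-2,4-dimethoxyphenylboronic acid F8. Chan–Lam coupling of F8 with 8 (Cu(OAc)2, pyridine, 4 Å MS, CH2Cl2, air, rt) should give 10.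

**Step 7.** Formylation at the crowded carbon between OH and aryloxy may stall at low conversion, or the hydroxymethyl intermediate may condense with a second phenol. Fallback, from 12 back to 14: install the carbon at the alcohol oxidation level under boron templating. PhB(OH)2, paraformaldehyde and catalytic propionic acid in refluxing toluene should give the 2-phenyl-4H-1,3,2-benzodioxaborin F9. Exchange with propane-1,3-diol should free the ortho-hydroxymethyl phenol F10. BnBr with K2CO3 should benzylate only the phenol to give F11. MnO2 in CH2Cl2 should oxidise the benzylic alcohol to 14.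

**Step 12.** The oxidant may also dearomatise the ring C phenol, or the aryloxyquinone may suffer substitution once formed. Fallback, from 21 back to 22: mask the ring C phenol first. One equivalent of TBSCl with imidazole in DMF at 0 °C should silylate the less hindered ring C phenol to give F12. PhI(OAc)2 in MeCN–H2O should then oxidise ring A alone to the silyl-protected quinone F13. KHF2 in MeOH should cleave the aryl silyl ether to 22.

## Further compounds

F1 | step 10 | N-nitroso derivative of macrocyclic amine 17 | COc1cc(OC)c2c(c1OCc1ccccc1)CN(N=O)Cc1ccc(cc1)Oc1cc(ccc1OCc1ccccc1)CCc1cccc(c1)O2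
F2 | step 10 | N-amino derivative of macrocyclic amine 17 (1,1-disubstituted hydrazine) | COc1cc(OC)c2c(c1OCc1ccccc1)CN(N)Cc1ccc(cc1)Oc1cc(ccc1OCc1ccccc1)CCc1cccc(c1)O2
F3 | step 9 | N-(2-nitrobenzenesulfonyl) analogue of 14 (sulfonamide aldehyde) | O=S(=O)(NCc1ccc(Oc2cc(CCc3cccc(Oc4c(C=O)c(OCc5ccccc5)c(OC)cc4OC)c3)ccc2OCc2ccccc2)cc1)c1ccccc1[N+](=O)[O-]
F4 | step 9 | benzylic alcohol from F3 (sulfonamide alcohol) | O=S(=O)(NCc1ccc(Oc2cc(CCc3cccc(Oc4c(CO)c(OCc5ccccc5)c(OC)cc4OC)c3)ccc2OCc2ccccc2)cc1)c1ccccc1[N+](=O)[O-]
F5 | step 9 | N-(2-nitrobenzenesulfonyl) derivative of macrocyclic amine 17 | COc1cc(OC)c2c(c1OCc1ccccc1)CN(Cc1ccc(cc1)Oc1cc(ccc1OCc1ccccc1)CCc1cccc(c1)O2)S(=O)(=O)c1ccccc1[N+](=O)[O-]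
F6 | step 4 | 4-{2-(benzyloxy)-5-(3-hydroxyphenethyl)phenoxy}benzonitrile | N#Cc1ccc(Oc2cc(CCc3cccc(O)c3)ccc2OCc2ccccc2)cc1
F7 | step 5 | 2,4-dimethoxy-5-(4,4,5,5-tetramethyl-1,3,2-dioxaborolan-2-yl)benzaldehyde | COc1cc(OC)c(cc1C=O)B1OC(C)(C)C(C)(C)O1
F8 | step 5 | 5-formyl-2,4-dimethoxyphenylboronic acid | COc1cc(OC)c(cc1C=O)B(O)O
F9 | step 7 | 2-phenyl-4H-1,3,2-benzodioxaborin formed on ring A of 12 (boron bridging the phenol oxygen and the new CH2O) | CC(C)(C)OC(=O)NCc1ccc(Oc2cc(CCc3cccc(Oc4c5COB(c6ccccc6)Oc5c(OC)cc4OC)c3)ccc2OCc2ccccc2)cc1
F10 | step 7 | ortho-hydroxymethyl phenol from 12 (CH2OH in place of CHO of 13) | CC(C)(C)OC(=O)NCc1ccc(Oc2cc(CCc3cccc(Oc4c(CO)c(O)c(OC)cc4OC)c3)ccc2OCc2ccccc2)cc1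
F11 | step 7 | benzylic alcohol corresponding to 14 (CH2OH in place of CHO) | CC(C)(C)OC(=O)NCc1ccc(Oc2cc(CCc3cccc(Oc4c(CO)c(OCc5ccccc5)c(OC)cc4OC)c3)ccc2OCc2ccccc2)cc1
F12 | step 12 | ring C tert-butyldimethylsilyl ether of bis-phenol 21 | COc1cc(OC)c2c(c1O)CCc1ccc(cc1)Oc1cc(ccc1O[Si](C)(C)C(C)(C)C)CCc1cccc(c1)O2
F13 | step 12 | ring C tert-butyldimethylsilyl ether of target 22 | COC1=CC(=O)C2=C(CCc3ccc(cc3)Oc3cc(ccc3O[Si](C)(C)C(C)(C)C)CCc3cccc(c3)O2)C1=O
A1 | alternative 1 | open-chain quinone with ring C as 2,6-dibromophenol and ring B as 2,6-dichlorophenol | COC1=CC(=O)C(Oc2cccc(CCc3cc(Br)c(O)c(Br)c3)c2)=C(CCc2cc(Cl)c(O)c(Cl)c2)C1=O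
A2 | alternative 1 | target macrocycle carrying two chlorines on ring B and one bromine on ring C | COC1=CC(=O)C2=C(CCc3cc(Cl)c(c(Cl)c3)Oc3cc(cc(Br)c3O)CCc3cccc(c3)O2)C1=O
A3 | alternative 2 | macrocyclic 4-hydroxy-4-(methoxyethynyl)cyclobutenone (3-aryloxy from ring D, 2-alkyl bridge to ring B, ring C as benzyl ether) | COC#CC1(O)C(=O)C2=C1Oc1cccc(c1)CCc1ccc(OCc3ccccc3)c(c1)Oc1ccc(CC2)cc1
A4 | alternative 2 | target quinone macrocycle as its ring C benzyl ether | COC1=CC(=O)C2=C(CCc3ccc(cc3)Oc3cc(ccc3OCc3ccccc3)CCc3cccc(c3)O2)C1=O
A5 | alternative 3 | open-chain enyne: ethynyl ether on the ring A oxygen and but-3-enyl chain on ring C | COc1cc(OC)c(OC#C)c(CCc2ccc(Oc3cc(CCC=C)ccc3OCc3ccccc3)cc2)c1OCc1ccccc1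
A6 | alternative 3 | eighteen-membered macrocyclic 2-aryloxy-1,3-diene (E ring alkene, exocyclic methylene) | COc1cc(OC)c2c(c1OCc1ccccc1)CCc1ccc(cc1)Oc1cc(ccc1OCc1ccccc1)CC/C=C/C(=C)O2
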